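The numbers of this flask were set for the occasion; the flask was simulated.

What is left of the second nucleophile at the end tells you how much solvolysis product was made. The capture step and the solvolysis step draw on the same intermediate, so the solvolysis product in moles per litre equals the natural logarithm of charge over leftover, divided by the selectivity factor, the capture constant over the solvolysis constant, here 5.19 /M.

the same everywhere: substrate 0.25 M; gas 130 mM (held); time 15 min

| flask | second nucleophile |
|---|---|
| teal | 0.230 M |
| grey | 0.560 M |

    substrate → intermediate (k1 = 0.00627 /s)
    first nucleophile + intermediate → target (k2 = 1.20 /M/s)
    second nucleophile + intermediate → other capture product (k3 = 8.41 /M/s)
    intermediate → solvolysis product (k4 = 1.62 /s)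
    gas ⇌ first nucleophile, rate k5*(csat - [first nucleophile]) (k5 = 0.00408 /s, csat = 130 mM)

- at the start none of first nucleophile is dissolved
- run time (teal): 15 min

* which of these there is most of at the end, counted by the substrate in it, teal (solvolysis product / target / other capture product / substrate)
* which of these there is most of at the end, counted by the substrate in it, grey (solvolysis product / target / other capture product / substrate)
* how much there is at the end of the one of these that leads, in percent of the substrate charged: teal
* how much there is at the end of the one of these that leads, in percent of the substrate charged: grey

The substrate has a half-life of 1.8 min, so 0.354 % of it remains at the end. Solvolysis by itself gives the intermediate a lifetime of 0.617 s, far shorter than the substrate's 159 s, so the intermediate stays at a steady state and you can follow the split from moment to moment: capture stands to solvolysis as the selectivity factor times the free second nucleophile stands to one.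

Leave the target aside for the moment. In teal, holding the second nucleophile at its charge gives solvolysis product a lower bound of 45.6 %, and the end level which that implies gives an upper bound of 67.2 %. In grey, the same two steps put other capture product below 74.4 % and above 66.0 %. Taking the mean of charge and end level gives a middle estimate of 54.3 % of solvolysis product in teal and 70.8 % of other capture product in grey.

The correction is the target. Weighted over the substrate's decay, the dissolved first nucleophile stands near 51.2 mM, so the target takes 2.06 % of the flow in teal and 1.11 % in grey. I commit to solvolysis product leading at 53.2 % in teal and other capture product leading at 70.0 % in grey.

The forecast gives solvolysis product at 52.5 % in teal and other capture product at 70 % in grey, each above my lower bound and below my upper one: “solvolysis narrowly wins in teal and the other capture product clearly wins in grey”.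

The simulation gives solvolysis product at 52.3 % in teal and other capture product at 69.8 % in grey.

In teal, the leftover of 50.7 % and the selectivity factor return 52.3 % of solvolysis product. The neighbour is like grey but charged with 0.14 M of second nucleophile. The same reckoning starts from a lower bound of 57.9 % of solvolysis product, and the mean and the target correction bring it to 67.0 %. Its leftover of 42.9 % returns 65.2 %. The simulation of that neighbour ends with solvolysis product in the lead at 65.2 %.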